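Start from the product. In the east run at 50.0 min, monomer in chains and free monomer add to 100%, so read the product from what free monomer has lost.

all flasks: free monomer 2.8 M
- north-east: transfer agent 0.028 M; initiator 62 mM; run made earlier
- east: transfer agent 0.028 M; initiator 170 mM; run made earlier
- south-west: transfer agent 0.028 M; initiator 530 mM; run made earlier
- oak: transfer agent 0.0280 M; initiator 600 mM; time 50 min
- ash: transfer agent 0.0280 M; initiator 400 mM; time 50 min
- birch: transfer agent 0.0280 M; initiator 200 mM; time 50 min
- larch: transfer agent 0.0280 M; initiator 140 mM; time 50 min
- maple: transfer agent 0.0280 M; initiator 100 mM; time 50 min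
- alder: transfer agent 0.0280 M; initiator 50 mM; time 50 min

| run | time / min | monomer in chains / % | free monomer / % |
|---|---|---|---|
| north-east | 10.0 | 28.0 | 71.8 |
| north-east | 20.0 | 31.2 | 69.4 |
| north-east | 30.0 | 31.1 | 67.5 |
| north-east | 40.0 | 32.4 | 67.9 |
| north-east | 50.0 | 32.3 | 67.4 |
| east | 10.0 | 57.5 | 41.2 |
| east | 20.0 | 65.9 | 34.8 |
| east | 30.0 | 66.7 | 33.2 |
| east | 40.0 | 68.0 | 31.7 |
| east | 50.0 | 69.2 | 31.0 |
| south-west | 4.00 | 76.2 | 25.0 |
| south-west | 12.0 | 92.7 | 7.1 |
| south-west | 25.0 | 97.6 | 2.5 |
| south-west | 40.0 | 98.4 | 1.9 |
| south-west | 50.0 | 97.8 | 0.2 |

(scatter of a reading: 0.5 percentage points)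



- the flasks put in order of amount of monomer in chains, in percent of the free monomer charged, best first, at 50 min (oak / ash / birch / larch / maple / alder)
- the same order at 10 min (oak / ash / birch / larch / maple / alder)
- the amount of monomer in chains, in percent of the free monomer charged of the flask you put first, at 50 min
- the amount of monomer in chains, in percent of the free monomer charged of the flask you put last, at 50 min

Ask first where a flask ends. East gains 8.4 percentage points from 10.0 min to 20.0 min, more than the 2.5 points from 30.0 min to 50.0 min, so treat 50.0 min as near the stall.

Now call the natural logarithm of charge over free monomer left the dose, a measure that adds up if the loss is first order in free monomer. North-east reaches 0.395 and east 1.17. Divide by initiator: east gives 6.89 L mol⁻¹, which would put alder at 29.1%. But north-east gives 6.36 L mol⁻¹, less, and a scatter of 0.5 points does not cover that gap.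

So reforge this weak link and let the line miss zero. Reckon 7.19 L mol⁻¹ from those two runs: this is the dose per extra initiator. The line then reaches zero dose at 7.14 mM of initiator, itself a reading. Test it on south-west at 50.0 min, the time the line was built for, since that run did not shape it: the line leaves 2.33% free monomer, the free monomer reading is 0.2%, and the monomer in chains reading falls 2.20% short of the charge. These two readings of one quantity lie 2 points apart, so take south-west as a test to about that width. Commit to 98.6% for oak and 26.5% for alder. Order the flasks by initiator at both times, since at 10.0 min east also stands above north-east.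

The forecast gave oak > ash > birch > larch > maple > alder at 50 min and oak > ash > birch > larch > maple > alder at 10 min, with 98.7% and 26.5%, on its own fit: “A small threshold of about 8 mM, with slope 0.0072 per mM, fits equally well.”

The flasks give oak > ash > birch > larch > maple > alder at 50 min, oak > ash > birch > larch > maple > alder at 10 min, with 99.2% and 26.7%, so the forecast held.

    free monomer + initiator → living end + monomer in chains (k = 1.70 L mol⁻¹ min⁻¹)
    free monomer + living end → monomer in chains + living end, rate k2*[living end]*[free monomer] (k = 1.20 L mol⁻¹ min⁻¹)
    living end + transfer agent → dead chain (kL = 2.50 L mol⁻¹ min⁻¹)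
    living end → dead end (k = 0.150 min⁻¹)
    2 initiator ⇌ resting dimer (K = 160 L mol⁻¹, k = 3.90 L mol⁻¹ min⁻¹)

In oak at 1.71 min, living end has a half-life of 4.6 min by the step to dead end, far shorter than the run, and 99.5% of the growth up to 50 min is behind it at 25.0 min. In alder 0.0082% of the initiator charge is left beside 73% of the free monomer, and the dose there is 0.310 against the line's 0.308.

Take a neighbour of oak charged with 0.36 M of initiator: the dose per extra initiator gives 92.1%. The flask gives 93.1%.

The readings are calculated for substances that don't exist; scatter was added.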